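**Retrosynthetic overview**

1. Guaiane numbering: C1 ring-fusion CH, C2 H2, C3 =O, C4 (Me)=, C5 ring-fusion sp2 C, C6 H2, C7 (CMe2OAc), C8 (O-isobutyryl), C9 H2, C10 (Me), C11 carbinol carbon. The cyclopentenone C1–C2–C3–C4–C5 is closed last, on a finished cycloheptene, by a gold(I) Rautenstrauch rearrangement of the 1-ethynylallyl acetate 18 (C1–C2 bond; C3 oxygen delivered by 1,2-acetoxy shift).
2. Enabling feature: the 2-methylcyclopent-2-enone (C3=O between C2H2 and methyl-bearing C4, tetrasubstituted C4=C5, with C5 and C1 shared with the seven-membered ring) is the retron HC2≡C3–C4(Me)(OAc)–C5=C1 of a cycloheptenyl carbinol. The C10 methyl next to C1, cis to the C7 and C8 groups, steers the closure.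
3. 18 ⇒ 1-acetylcycloheptene 16 (acetylide addition, O-acetylation) ⇒ ring-closing metathesis (C1=C5) of the acyclic α-methylene ketone 15; the seven-membered ring is formed first.
4. 15 ⇒ auxiliary-controlled syn-aldol (C7–C8) of bromopentenoyl imide 7 with aldehyde 3 (C10 from a catalytic asymmetric vinyl conjugate addition), then ester → C11 carbinol, the two esters of the target, and a Stille acetyl installation.

Key step: step 11

Remark: 4-bromopent-4-enoic acid is taken as a purchasable building block; the propargylic carbon C4 of 18 is formed without control and both epimers are carried into step 11, where this centre becomes sp2.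

**Route**

Step 1
Reactants: 1 (E)-but-2-enal; 2 potassium (E)-trifluoro(styryl)borate
Product: 3 (S,E)-3-methyl-5-phenylpent-4-enal
Conditions: (2R,5R)-5-benzyl-2-tert-butyl-3-methylimidazolidin-4-one·HCl (20 mol %), HF (1 equiv), DME, −20 °C
Reagents that add atoms: none
Why: Iminium-catalysed enantioselective conjugate addition of a vinyl trifluoroborate to an enal (organocatalytic vinyl Friedel–Crafts-type alkylation); the benzyl arm of the (2R,5R)-imidazolidinone should shield the Re face of C-β of the E-iminium ion so that the styryl group adds to the Si face and sets C10 as S, while HF traps boron as KBF4.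

Step 2
Reactants: 4 (S)-4-benzyloxazolidin-2-one; 5 4-bromopent-4-enoic acid
Product: 7 (S)-4-benzyl-3-(4-bromopent-4-enoyl)oxazolidin-2-one, via mixed pivalic anhydride 6 (not isolated)
Conditions: PivCl, Et3N, THF, −20 °C; then 4, LiCl, −20 °C → rt
Reagents that add atoms: none
Why: N-acylation of the oxazolidinone through the mixed pivalic anhydride (LiCl/Et3N protocol) avoids a strong base and leaves the vinyl bromide untouched; no stereocentre is formed.

Step 3
Reactants: 7 (S)-4-benzyl-3-(4-bromopent-4-enoyl)oxazolidin-2-one; 3 (S,E)-3-methyl-5-phenylpent-4-enal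
Product: 9 (S)-4-benzyl-3-[(2S,3R,5S,E)-2-(2-bromoallyl)-3-hydroxy-5-methyl-7-phenylhept-6-enoyl]oxazolidin-2-one, via Z-boron enolate 8 (not isolated)
Conditions: Bu2BOTf, iPr2NEt, CH2Cl2, −78 → 0 °C; 3, −78 → 0 °C; then pH 7 buffer, MeOH, H2O2
Reagents that add atoms: none
Why: Evans syn-aldol: the Z-boron enolate reacts through a chair Zimmerman–Traxler transition state on the face away from the benzyl group, which should give the 7S,8R (syn) adduct under auxiliary control irrespective of the remote C10 centre.

Step 4
Reactants: 9 syn-aldol imide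
Product: 10 methyl (2S,3R,5S,E)-2-(2-bromoallyl)-3-hydroxy-5-methyl-7-phenylhept-6-enoate
Conditions: MeMgBr, MeOH (→ MeOMgBr), CH2Cl2, 0 °C; aq NH4Cl
Reagents that add atoms: methanol CO
Why: Transesterification with methoxymagnesium bromide cleaves the exocyclic acyl group of the imide selectively, frees the auxiliary for re-use, and at 0 °C should neither epimerise C7 nor trigger retro-aldol.

Step 5
Reactants: 10 β-hydroxy methyl ester
Product: 11 (3S,4R,6S,E)-3-(2-bromoallyl)-2,6-dimethyl-8-phenyloct-7-ene-2,4-diol
Conditions: MeMgBr (5 equiv), THF, −20 → 0 °C; aq NH4Cl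
Reagents that add atoms: methylmagnesium bromide C[Mg]Br
Why: Double Grignard addition to the ester builds the C11 dimethylcarbinol; the C8 hydroxyl is masked in the flask as its magnesium alkoxide, and the vinyl bromide and styrene are inert to MeMgBr.

Step 6
Reactants: 11 diol
Product: 12 (3S,4R,6S,E)-3-(2-bromoallyl)-2-hydroxy-2,6-dimethyl-8-phenyloct-7-en-4-yl 2-methylpropanoate
Conditions: iPrCOCl (1.1 equiv), pyridine, DMAP (cat.), CH2Cl2, 0 °C
Reagents that add atoms: isobutyryl chloride CC(C)C(Cl)=O
Why: Chemoselective acylation: the secondary C8 hydroxyl reacts with the acid chloride at 0 °C whereas the tertiary C11 carbinol does not, so the isobutyrate of the target is placed without a protecting group.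

Step 7
Reactants: 12 hydroxy isobutyrate
Product: 13 (3S,4R,6S,E)-2-acetoxy-3-(2-bromoallyl)-2,6-dimethyl-8-phenyloct-7-en-4-yl 2-methylpropanoate
Conditions: Ac2O, Sc(OTf)3 (2 mol %), MeCN, −20 °C
Reagents that add atoms: acetic anhydride CC(=O)OC(C)=O
Why: Lewis-acid-catalysed acetylation with acetic anhydride esterifies a hindered tertiary alcohol at low temperature without elimination; this installs the C11 acetate of the target, which from here on serves as its own protecting group.

Step 8
Reactants: 13 bromoalkene diester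
Product: 15 (3S,4R,6S,E)-2-acetoxy-2,6-dimethyl-3-(2-methylene-3-oxobutyl)-8-phenyloct-7-en-4-yl 2-methylpropanoate, via 2-ethoxydiene 14 (not isolated)
Conditions: tributyl(1-ethoxyvinyl)stannane, Pd(PPh3)4 (5 mol %), toluene, 90 °C; then 1 M HCl, THF, 0 °C → rt
Reagents that add atoms: tributyl(1-ethoxyvinyl)stannane CCCC[Sn](CCCC)(CCCC)C(=C)OCC; water O
Why: Stille coupling of the 2-bromoalkene with the acetyl-anion equivalent 1-ethoxyvinylstannane, followed by mild acid hydrolysis of the enol ether, should give the α-methylene methyl ketone (C4 with its methyl) with both esters intact.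

Step 9
Reactants: 15 α-methylene ketone
Product: 16 (1R,2S,6S)-4-acetyl-2-(2-acetoxypropan-2-yl)-6-methylcyclohept-4-en-1-yl 2-methylpropanoate
Conditions: Hoveyda–Grubbs II (10 mol %), toluene (2 mM), 80 °C
Reagents that add atoms: none
Why: Ring-closing metathesis between the styrenyl alkene (C1) and the 1,1-disubstituted enone alkene (C5) closes the seven-membered ring with loss of styrene and fixes the C1=C5 double bond regiochemically; the three stereocentres are not touched.

Step 10
Reactants: 16 1-acetylcycloheptene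
Product: 18 (1R,2S,6S)-4-(2-acetoxybut-3-yn-2-yl)-2-(2-acetoxypropan-2-yl)-6-methylcyclohept-4-en-1-yl 2-methylpropanoate (both C4 epimers), via bromomagnesium alkoxide 17 (not isolated)
Conditions: HC≡CMgBr (1.5 equiv), LaCl3·2LiCl, THF, −78 → −20 °C; then Ac2O, DMAP (cat.), −20 °C → rt; aq NH4Cl
Reagents that add atoms: ethynylmagnesium bromide C#C[Mg]Br; acetic anhydride CC(=O)OC(C)=O
Why: 1,2-Addition of an acetylide Grignard reagent to the ketone (La(III) suppresses enolisation, and at low temperature the ketone is far more electrophilic than the hindered isobutyrate and tertiary acetate), then in-flask O-acetylation of the tertiary alkoxide, should give the Rautenstrauch substrate; the new C4 centre is not controlled and need not be.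

Step 11
Reactants: 18 tertiary 1-ethynylallyl acetate
Product: 20 CNP0197994.1, (1R,7S,8R,10S)-11-acetoxy-8-isobutyryloxyguai-4-en-3-one, via cyclopentadienyl acetate 19 (not isolated)
Conditions: Ph3PAuCl (5 mol %), AgSbF6 (5 mol %), MeCN (2% H2O), −20 °C → rt
Reagents that add atoms: none
Why: Au(I) activates the terminal alkyne, the acetate carbonyl attacks C3, and the 1,2-acyloxy shift gives a vinylgold/3-acetoxypentadienyl cation (Au–C2=C3(OAc)–C4(Me)=C5–C1+) that closes to cyclopentadienyl acetate 19, which wet acetonitrile hydrolyses to the conjugated enone; the closest known reaction type is the gold(I)-catalysed Rautenstrauch rearrangement of 1-ethynyl-2-propenyl esters to cyclopent-2-enones, cycloalkenyl substrates included. The five-membered ring closes by C2–C1 bond formation in a 4π-conrotatory (Nazarov-like, formally 5-endo) cyclisation onto the ring alkene. The only new stereocentre, C1, should be set by substrate control: C2 bonds to the face of C1 opposite the adjacent C10 methyl (which lies on the same face as the C8 and C7 substituents), giving H1 cis to that methyl as in the target. The C4 carbinol centre is destroyed, and both epimers of 18 should converge because the tertiary, doubly activated C4–O bond ionises readily and the acyloxy shift is reversible. The step needs 1,2- rather than 1,3-acyloxy migration, which the terminal alkyne secures, and chemoselectivity among three esters, which is secured because only the propargylic acetate can reach the alkyne. In one operation it creates the C1–C2 bond, the C3 carbonyl, the tetrasubstituted C4=C5 alkene and the C1 configuration from a monocyclic enyne.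

**Compound list**

1 | (E)-but-2-enal (crotonaldehyde) | C/C=C/C=O | starting material
2 | potassium (E)-trifluoro(styryl)borate | [K+].F[B-](F)(F)/C=C/c1ccccc1 | starting material
3 | (S,E)-3-methyl-5-phenylpent-4-enal | O=CC[C@H](C)/C=C/c1ccccc1 | intermediate
4 | (S)-4-benzyloxazolidin-2-one | O=C1N[C@@H](Cc2ccccc2)CO1 | starting material
5 | 4-bromopent-4-enoic acid | OC(=O)CCC(Br)=C | starting material
6 | 4-bromopent-4-enoic pivalic anhydride | CC(C)(C)C(=O)OC(=O)CCC(Br)=C | intermediate
7 | (S)-4-benzyl-3-(4-bromopent-4-enoyl)oxazolidin-2-one | O=C1OC[C@H](Cc2ccccc2)N1C(=O)CCC(Br)=C | intermediate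
8 | (Z)-dibutylboron enolate of 7 | O=C1OC[C@H](Cc2ccccc2)N1/C(OB(CCCC)CCCC)=C/CC(Br)=C | intermediate
9 | (S)-4-benzyl-3-[(2S,3R,5S,E)-2-(2-bromoallyl)-3-hydroxy-5-methyl-7-phenylhept-6-enoyl]oxazolidin-2-one | O=C1OC[C@H](Cc2ccccc2)N1C(=O)[C@@H](CC(Br)=C)[C@H](O)C[C@H](C)/C=C/c3ccccc3 | intermediate
10 | methyl (2S,3R,5S,E)-2-(2-bromoallyl)-3-hydroxy-5-methyl-7-phenylhept-6-enoate | COC(=O)[C@@H](CC(Br)=C)[C@H](O)C[C@H](C)/C=C/c1ccccc1 | intermediate
11 | (3S,4R,6S,E)-3-(2-bromoallyl)-2,6-dimethyl-8-phenyloct-7-ene-2,4-diol | CC(C)(O)[C@@H](CC(Br)=C)[C@H](O)C[C@H](C)/C=C/c1ccccc1 | intermediate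
12 | (3S,4R,6S,E)-3-(2-bromoallyl)-2-hydroxy-2,6-dimethyl-8-phenyloct-7-en-4-yl 2-methylpropanoate | CC(C)(O)[C@@H](CC(Br)=C)[C@H](OC(=O)C(C)C)C[C@H](C)/C=C/c1ccccc1 | intermediate
13 | (3S,4R,6S,E)-2-acetoxy-3-(2-bromoallyl)-2,6-dimethyl-8-phenyloct-7-en-4-yl 2-methylpropanoate | CC(=O)OC(C)(C)[C@@H](CC(Br)=C)[C@H](OC(=O)C(C)C)C[C@H](C)/C=C/c1ccccc1 | intermediate
14 | 2-ethoxydiene (enol ether of 15; 3-ethoxy-2-methylenebut-3-enyl side chain on C7) | CC(=O)OC(C)(C)[C@@H](CC(=C)C(=C)OCC)[C@H](OC(=O)C(C)C)C[C@H](C)/C=C/c1ccccc1 | intermediate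
15 | (3S,4R,6S,E)-2-acetoxy-2,6-dimethyl-3-(2-methylene-3-oxobutyl)-8-phenyloct-7-en-4-yl 2-methylpropanoate | CC(=O)OC(C)(C)[C@@H](CC(=C)C(C)=O)[C@H](OC(=O)C(C)C)C[C@H](C)/C=C/c1ccccc1 | intermediate
16 | (1R,2S,6S)-4-acetyl-2-(2-acetoxypropan-2-yl)-6-methylcyclohept-4-en-1-yl 2-methylpropanoate | CC(=O)OC(C)(C)[C@H]1CC(C(C)=O)=C[C@@H](C)C[C@H]1OC(=O)C(C)C | intermediate
17 | bromomagnesium alkoxide of the tertiary propargylic alcohol from 16 (C4 epimers) | CC(=O)OC(C)(C)[C@H]1CC(C(C)(O[Mg]Br)C#C)=C[C@@H](C)C[C@H]1OC(=O)C(C)C | intermediate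
18 | (1R,2S,6S)-4-(2-acetoxybut-3-yn-2-yl)-2-(2-acetoxypropan-2-yl)-6-methylcyclohept-4-en-1-yl 2-methylpropanoate (C4 epimers) | CC(=O)OC(C)(C)[C@H]1CC(C(C)(OC(C)=O)C#C)=C[C@@H](C)C[C@H]1OC(=O)C(C)C | intermediate
19 | bicyclic cyclopentadienyl acetate (3-acetoxy-guaia-2,4-diene bearing the 8-isobutyrate and 11-acetate) | CC(=O)OC(C)(C)[C@H]1CC2=C(C)C(OC(C)=O)=C[C@@H]2[C@@H](C)C[C@H]1OC(=O)C(C)C | intermediate
20 | CNP0197994.1, (1R,7S,8R,10S)-11-acetoxy-8-isobutyryloxyguai-4-en-3-one | CC(=O)OC(C)(C)[C@H]1CC2=C(C)C(=O)C[C@@H]2[C@@H](C)C[C@H]1OC(=O)C(C)C | target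

**Step count**

Total steps: 11. Longest linear sequence: 10 steps (steps 2–11); step 1 is a one-step branch.

**Steps most likely to fail, with fallbacks**

Step 11. Facial control at C1 may be lost if the C4 configuration of one epimer of 18 is relayed into the ring closure instead of control by the C10 methyl, or the substrate may divert into 1,3-acyloxy shift (allene) chemistry. The fallback sets out from 18 and replaces kinetic by thermodynamic control. The rearrangement is run under the palladium(II) protocol (PdCl2(MeCN)2, AcOH, MeCN, 60 °C), which should give the enone without regard to C1, that is 20 together with its C1 epimer, 1-epi-20 F1. The mixture is then treated with DBU in toluene at 60 °C. C1–H is the γ-hydrogen of the enone, so the C3–C4–C5–C1 dienolate should equilibrate this centre towards the epimer with C2 trans to the C10 methyl; that this is the more stable epimer is an expectation. The route is rejoined at 20.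

Step 9. Initiation may be slow because neither the α-branched styrenyl alkene nor the electron-poor 1,1-disubstituted enone alkene loads the ruthenium carbene well, so dimerisation or oligomerisation of 15 may outrun ring closure. The fallback sets out from 15 and moves the metathesis to the alcohol oxidation level. Luche reduction (NaBH4, CeCl3, MeOH, −40 °C) should give the allylic alcohol F2 (C4 epimers), whose 1,1-disubstituted allylic alkene is a better partner. Ring-closing metathesis (Grubbs II, CH2Cl2, 40 °C) should give the cycloheptenyl carbinol F3, and Dess–Martin oxidation returns to 16.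

Step 10. The acetylide may attack the acetate or isobutyrate or merely enolise the methyl ketone, and acetylation of the hindered tertiary alkoxide may stay incomplete. The fallback sets out from diol 11 and postpones all acylations, so that the hydroxyl groups travel as alkoxides. Stille coupling of 11 with the same stannane gives the ethoxydiene diol F4, hydrolysed without isolation to the hydroxy α-methylene ketone F5. Ring-closing metathesis gives the cyclic diol enone F6, and excess HC≡CMgBr gives the triol F7. Isobutyryl chloride/pyridine at 0 °C acylates only the secondary hydroxyl to give the isobutyrate diol F8, and Ac2O/DMAP/Et3N then acetylates both tertiary hydroxyls to reach 18.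

**Further compounds**

F1 | step 11 | 1-epi-20 (C1 epimer of the target) | CC(=O)OC(C)(C)[C@H]1CC2=C(C)C(=O)C[C@H]2[C@@H](C)C[C@H]1OC(=O)C(C)C
F2 | step 9 | allylic alcohol from 1,2-reduction of 15 (3-hydroxy-2-methylenebutyl side chain, C4 epimers) | CC(=O)OC(C)(C)[C@@H](CC(=C)C(C)O)[C@H](OC(=O)C(C)C)C[C@H](C)/C=C/c1ccccc1
F3 | step 9 | (1R,2S,6S)-2-(2-acetoxypropan-2-yl)-4-(1-hydroxyethyl)-6-methylcyclohept-4-en-1-yl 2-methylpropanoate (C4 epimers) | CC(=O)OC(C)(C)[C@H]1CC(C(C)O)=C[C@@H](C)C[C@H]1OC(=O)C(C)C
F4 | step 10 | ethoxydiene diol (Stille product of 11) | CC(C)(O)[C@@H](CC(=C)C(=C)OCC)[C@H](O)C[C@H](C)/C=C/c1ccccc1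
F5 | step 10 | (5S,6R,8S,E)-6-hydroxy-5-(2-hydroxypropan-2-yl)-8-methyl-3-methylene-10-phenyldec-9-en-2-one | CC(C)(O)[C@@H](CC(=C)C(C)=O)[C@H](O)C[C@H](C)/C=C/c1ccccc1
F6 | step 10 | 1-[(4R,5S,7S)... cyclic diol enone: 4-acetyl-2-(2-hydroxypropan-2-yl)-6-methylcyclohept-4-en-1-ol (1R,2S,6S) | CC(C)(O)[C@H]1CC(C(C)=O)=C[C@@H](C)C[C@H]1O
F7 | step 10 | triol: (1R,2S,6S)-4-(2-hydroxybut-3-yn-2-yl)-2-(2-hydroxypropan-2-yl)-6-methylcyclohept-4-en-1-ol (C4 epimers) | CC(C)(O)[C@H]1CC(C(C)(O)C#C)=C[C@@H](C)C[C@H]1O
F8 | step 10 | (1R,2S,6S)-4-(2-hydroxybut-3-yn-2-yl)-2-(2-hydroxypropan-2-yl)-6-methylcyclohept-4-en-1-yl 2-methylpropanoate (C4 epimers) | CC(C)(O)[C@H]1CC(C(C)(O)C#C)=C[C@@H](C)C[C@H]1OC(=O)C(C)C
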